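**Plan**

1. Retrosynthesis: the CH2OH end of the hydroxypropyl arm is cut back to a vinyl group (vinyl + CO). The ring is then opened at two bonds at once, the ring CH2–CH2 bond and the bond from the alkylidene ring carbon to the ring CH that carries the arm, which releases 2-methylbuta-2,3-dien-1-ol and an open chain. Further cuts are the CH2–CH= bond of the skipped diene, the C=C of an allylic pivalate (metathesis) and the quaternary C–CH(CH3) bond ([3,3]).
2. Forward: Ireland–Claisen rearrangement of geranyl propanoate, then primary iodide, allylic oxidation of the arm, cross-metathesis to the allylic pivalate and allylic bromide. The alkenyl unit from (S)-citronellal is coupled on (chain complete), the only ring is closed by a carbomagnesiation/SN2′ annulation with the allenol, and hydroformylation/reduction finishes the arm.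
3. Stereochemistry: the quaternary/tertiary pair comes from the chair Claisen under a chiral boron controller, the side-chain stereocentre from (S)-citronellal, and the ring CH from the chair-like SN2′ closure. The exocyclic alkene geometry comes from a five-membered C–Mg–O chelate, and the two E alkenes from SeO2 oxidation and syn-hydrozirconation.
4. Enabling feature: in the target the O–CH2–C(CH3)=C(ring) unit has its oxygen cis to the ring CH. With magnesium on the ring sp2 carbon these atoms close a 2,5-dihydro-1,2-oxamagnesole ring, and the ring CH is the γ-carbon of an (E)-allylic ester whose other two carbons become the arm. One carbon–metal bond can therefore make both ring bonds, the six-membered ring, its last stereocentre and the tetrasubstituted alkene.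

Key step: step 11

Remark (assumption): the (R,R)-configured diazaborolidine of step 1 is taken to deliver the (2S,3S) acid 3; if its facial preference on this ester is the opposite, the (S,S) reagent is used and nothing else changes.

**Route**

Step 1
Reactants: 1 geranyl propanoate [(2E)-3,7-dimethylocta-2,6-dien-1-yl propanoate]
Product: 3 (2S,3S)-3-ethenyl-2,3,7-trimethyloct-6-enoic acid, via boron ketene acetal 2 (not isolated)
Conditions: (4R,5R)-2-bromo-4,5-diphenyl-1,3-bis{[3,5-bis(trifluoromethyl)phenyl]sulfonyl}-1,3,2-diazaborolidine (1.2 equiv, made in the flask from the bis-sulfonamide and BBr3 in CH2Cl2, volatiles removed), Et3N, toluene–hexane, −78 → 4 °C; aqueous acid work-up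
Reagents that add atoms: none
Why: Enantioselective boron-mediated Ireland–Claisen rearrangement: the E(O) boron ketene acetal (methyl cis to the allyloxy oxygen) and the (E)-trisubstituted alkene should pass through a chair transition state with both methyl groups axial, which sets the relative configuration of the quaternary and tertiary centres, while the C2-symmetric diazaborolidine selects the face.

Step 2
Reactants: 3 (2S,3S)-3-ethenyl-2,3,7-trimethyloct-6-enoic acid
Product: 4 (2S,3S)-3-ethenyl-2,3,7-trimethyloct-6-en-1-ol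
Conditions: LiAlH4, Et2O, 0 → 20 °C
Reagents that add atoms: none
Why: Hydride reduction of a carboxylic acid to the primary alcohol, which should leave both stereocentres untouched because the acid is present as its carboxylate.

Step 3
Reactants: 4 (2S,3S)-3-ethenyl-2,3,7-trimethyloct-6-en-1-ol
Product: 5 (6S,7S)-6-ethenyl-8-iodo-2,6,7-trimethyloct-2-ene
Conditions: I2, PPh3, imidazole, CH2Cl2, 0 → 20 °C
Reagents that add atoms: iodine, II
Why: Appel-type iodination of a primary alcohol by SN2 displacement at CH2, with no stereocentre involved.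

Step 4
Reactants: 5 (6S,7S)-6-ethenyl-8-iodo-2,6,7-trimethyloct-2-ene
Product: 6 (2E,6S,7S)-6-ethenyl-8-iodo-2,6,7-trimethyloct-2-en-1-ol
Conditions: SeO2 (cat.), t-BuOOH, salicylic acid (cat.), CH2Cl2, 20 °C
Reagents that add atoms: tert-butyl hydroperoxide, CC(C)(C)OO (oxygen atom, relayed by catalytic SeO2)
Why: SeO2 allylic oxidation (ene reaction then [2,3]-sigmatropic shift) should hydroxylate only the (E)-methyl group of the trisubstituted alkene, since the vinyl group on the quaternary carbon has no allylic hydrogen.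

Step 5
Reactants: 7 (2Z)-but-2-ene-1,4-diol
Product: 8 (2Z)-but-2-ene-1,4-diyl bis(2,2-dimethylpropanoate)
Conditions: pivaloyl chloride, pyridine, DMAP (cat.), CH2Cl2, 0 → 20 °C
Reagents that add atoms: pivaloyl chloride, CC(C)(C)C(Cl)=O
Why: Standard double acylation of a primary diol.

Step 6
Reactants: 6 (2E,6S,7S)-6-ethenyl-8-iodo-2,6,7-trimethyloct-2-en-1-ol; 8 (2Z)-but-2-ene-1,4-diyl bis(2,2-dimethylpropanoate)
Product: 9 (2E,4S,7E)-9-hydroxy-4-[(2S)-1-iodopropan-2-yl]-4,8-dimethylnona-2,7-dien-1-yl 2,2-dimethylpropanoate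
Conditions: 8 (3 equiv), second-generation Hoveyda–Grubbs catalyst (5 mol %), CH2Cl2, 40 °C
Reagents that add atoms: none
Why: Olefin cross-metathesis: the vinyl group on the quaternary carbon cannot readily homodimerise and should exchange with the symmetrical alkene 8 to give the (E)-allylic pivalate, while the trisubstituted alkene of the arm is too hindered to engage the ruthenium carbene.

Step 7
Reactants: 9 (2E,4S,7E)-9-hydroxy-4-[(2S)-1-iodopropan-2-yl]-4,8-dimethylnona-2,7-dien-1-yl 2,2-dimethylpropanoate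
Product: 10 (2E,4S,7E)-9-bromo-4-[(2S)-1-iodopropan-2-yl]-4,8-dimethylnona-2,7-dien-1-yl 2,2-dimethylpropanoate
Conditions: CBr4, PPh3, CH2Cl2, −20 → 0 °C
Reagents that add atoms: carbon tetrabromide, BrC(Br)(Br)Br
Why: Appel bromination of the primary allylic alcohol, which should keep the E geometry and leave the alkyl iodide and the pivalate alone at low temperature.

Step 8
Reactants: 11 (S)-citronellal [(3S)-3,7-dimethyloct-6-enal]
Product: 13 (3S)-3,7-dimethyloct-6-en-1-yne, via alkenyl nonaflate 12 (not isolated)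
Conditions: C4F9SO2F, phosphazene base P2-Et (2.5 equiv), DMF, −20 → 20 °C
Reagents that add atoms: none
Why: One-pot enol nonaflate formation and β-elimination turns the aldehyde into the terminal alkyne with the same carbon count; enolisation runs toward the α-CH2, so the stereocentre should not be touched.

Step 9
Reactants: 10 (2E,4S,7E)-9-bromo-4-[(2S)-1-iodopropan-2-yl]-4,8-dimethylnona-2,7-dien-1-yl 2,2-dimethylpropanoate; 13 (3S)-3,7-dimethyloct-6-en-1-yne
Product: 15 (2E,4S,7E,10E,12S)-4-[(2S)-1-iodopropan-2-yl]-4,8,12,16-tetramethylheptadeca-2,7,10,15-tetraen-1-yl 2,2-dimethylpropanoate, via alkenylzirconocene chloride 14 (not isolated)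
Conditions: 13, Cp2Zr(H)Cl, THF, 20 °C; then 10, Pd(PPh3)4 (5 mol %), THF, 0 → 20 °C
Reagents that add atoms: none
Why: Syn-hydrozirconation of the terminal alkyne gives the (E)-alkenylzirconium, and palladium-catalysed allyl–alkenyl cross-coupling at the unhindered CH2 terminus should give the skipped diene with both geometries retained, the allylic bromide adding to zerovalent palladium far faster than the allylic pivalate or the alkyl iodide.

Step 10
Reactants: 16 ethyl 2-methylbuta-2,3-dienoate
Product: 17 2-methylbuta-2,3-dien-1-ol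
Conditions: i-Bu2AlH (2.2 equiv), CH2Cl2, −78 → 0 °C
Reagents that add atoms: none
Why: Hydride reduction of the ester to the primary alcohol, which should leave the allene intact.

Step 11
Reactants: 15 (2E,4S,7E,10E,12S)-4-[(2S)-1-iodopropan-2-yl]-4,8,12,16-tetramethylheptadeca-2,7,10,15-tetraen-1-yl 2,2-dimethylpropanoate; 17 2-methylbuta-2,3-dien-1-ol
Product: 22 (2Z)-2-[(2S,3R,4R)-2-ethenyl-3,4-dimethyl-3-[(3E,6E,8S)-4,8,12-trimethyltrideca-3,6,11-trien-1-yl]cyclohexylidene]propan-1-ol, via alkyllithium 18 (not isolated), via alkylmagnesium bromide 19 (not isolated), via bromomagnesium allenyl alkoxide 20 (not isolated), via cyclic alkenylmagnesium alkoxide 21 (not isolated)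
Conditions: 15, t-BuLi (2.1 equiv), Et2O–pentane, −78 °C, then MgBr2·OEt2, −78 → −40 °C; slow addition to 17 (3 equiv, pre-treated with EtMgBr, 3 equiv, Et2O, 0 °C) and CuCl (0.3 equiv), −40 → 0 → 25 °C; aqueous NH4Cl
Reagents that add atoms: none
Why: Proposed new method: with CuCl the alkylmagnesium 19 should add across the terminal C=C of the allenyl alkoxide 20, alkyl to the CH2 terminus and metal to the central carbon, because only this regiochemistry lets the alkoxide close the five-membered C–Mg–O chelate 21, which places the metal (and so the later ring bond) cis to CH2O and the methyl cis to the new ring CH2. The chelated alkenyl metal, after transfer to copper, should then attack the γ-carbon of the (E)-allylic pivalate in an intramolecular anti-SN2′ substitution (6-exo-trig closure with the allyl unit outside the ring), forming the second bond, expelling pivalate and leaving a vinyl group on the new stereocentre. The closest known reaction types are the copper-catalysed, hydroxyl-directed carbomagnesiation of propargylic and allenic alcohols with electrophilic trapping of the cyclic alkenylmagnesium, and the copper-catalysed SN2′ substitution of allylic esters by Grignard reagents; joining them in one ring-forming cascade is the new element. The new stereocentre should be set in a chair-like transition state with both ring methyls equatorial, the long arm axial and the reacting allyl unit axial and anti to that arm, a placement reinforced by allylic 1,3-strain with the CH2O group on the exocyclic double bond. The step needs the alkyl group to reach the allene before any pivalate is attacked: the (E)-alkene makes intramolecular SN2 or SN2′ attack by the primary carbanion impossible (four-membered ring or trans-cyclohexene), and slow addition into excess 20 should disfavour the bimolecular path.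

Step 12
Reactants: 22 (2Z)-2-[(2S,3R,4R)-2-ethenyl-3,4-dimethyl-3-[(3E,6E,8S)-4,8,12-trimethyltrideca-3,6,11-trien-1-yl]cyclohexylidene]propan-1-ol
Product: 23 3-[(1S,2R,3R,6Z)-6-(1-hydroxypropan-2-ylidene)-2,3-dimethyl-2-[(3E,6E,8S)-4,8,12-trimethyltrideca-3,6,11-trien-1-yl]cyclohexyl]propanal
Conditions: Rh(acac)(CO)2 (1 mol %), BiPhePhos (3 mol %), CO/H2 (1:1, 5 bar), toluene, 45 °C
Reagents that add atoms: carbon monoxide, [C-]#[O+]
Why: Rhodium-catalysed hydroformylation with a bulky diphosphite should be selective for the single monosubstituted alkene and give the linear aldehyde, the di-, tri- and tetrasubstituted alkenes reacting far more slowly.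

Step 13
Reactants: 23 3-[(1S,2R,3R,6Z)-6-(1-hydroxypropan-2-ylidene)-2,3-dimethyl-2-[(3E,6E,8S)-4,8,12-trimethyltrideca-3,6,11-trien-1-yl]cyclohexyl]propanal
Product: 24 CNP0327981.1, (2Z)-2-[(2S,3R,4R)-2-(3-hydroxypropyl)-3,4-dimethyl-3-[(3E,6E,8S)-4,8,12-trimethyltrideca-3,6,11-trien-1-yl]cyclohexylidene]propan-1-ol
Conditions: NaBH4, MeOH, 0 °C
Reagents that add atoms: none
Why: Borohydride reduction of the aldehyde to the primary alcohol, with no stereocentre or alkene affected.

**Compound list**

1 | geranyl propanoate, (2E)-3,7-dimethylocta-2,6-dien-1-yl propanoate | CCC(=O)OC/C=C(\C)CCC=C(C)C | starting material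
2 | E(O) boron ketene acetal of 1 (methyl cis to the geranyloxy oxygen) carrying the (4R,5R)-diazaborolidine | C/C=C(\OC/C=C(\C)CCC=C(C)C)OB1N([C@H](c2ccccc2)[C@@H](c2ccccc2)N1S(=O)(=O)c1cc(cc(c1)C(F)(F)F)C(F)(F)F)S(=O)(=O)c1cc(cc(c1)C(F)(F)F)C(F)(F)F | intermediate
3 | (2S,3S)-3-ethenyl-2,3,7-trimethyloct-6-enoic acid | CC(C)=CCC[C@](C=C)(C)[C@H](C)C(=O)O | intermediate
4 | (2S,3S)-3-ethenyl-2,3,7-trimethyloct-6-en-1-ol | CC(C)=CCC[C@](C=C)(C)[C@H](C)CO | intermediate
5 | (6S,7S)-6-ethenyl-8-iodo-2,6,7-trimethyloct-2-ene | CC(C)=CCC[C@](C=C)(C)[C@H](C)CI | intermediate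
6 | (2E,6S,7S)-6-ethenyl-8-iodo-2,6,7-trimethyloct-2-en-1-ol | OC/C(C)=C/CC[C@](C=C)(C)[C@H](C)CI | intermediate
7 | (2Z)-but-2-ene-1,4-diol | OC/C=C\CO | starting material
8 | (2Z)-but-2-ene-1,4-diyl bis(2,2-dimethylpropanoate) | CC(C)(C)C(=O)OC/C=C\COC(=O)C(C)(C)C | intermediate
9 | (2E,4S,7E)-9-hydroxy-4-[(2S)-1-iodopropan-2-yl]-4,8-dimethylnona-2,7-dien-1-yl 2,2-dimethylpropanoate | OC/C(C)=C/CC[C@](/C=C/COC(=O)C(C)(C)C)(C)[C@H](C)CI | intermediate
10 | (2E,4S,7E)-9-bromo-4-[(2S)-1-iodopropan-2-yl]-4,8-dimethylnona-2,7-dien-1-yl 2,2-dimethylpropanoate | BrC/C(C)=C/CC[C@](/C=C/COC(=O)C(C)(C)C)(C)[C@H](C)CI | intermediate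
11 | (S)-citronellal, (3S)-3,7-dimethyloct-6-enal | CC(C)=CCC[C@H](C)CC=O | starting material
12 | (3S)-3,7-dimethylocta-1,6-dien-1-yl nonafluorobutane-1-sulfonate (E/Z mixture) | CC(C)=CCC[C@H](C)C=COS(=O)(=O)C(F)(F)C(F)(F)C(F)(F)C(F)(F)F | intermediate
13 | (3S)-3,7-dimethyloct-6-en-1-yne | CC(C)=CCC[C@H](C)C#C | intermediate
14 | chloro[(1E,3S)-3,7-dimethylocta-1,6-dien-1-yl]bis(cyclopentadienyl)zirconium | CC(C)=CCC[C@H](C)/C=C/[Zr](Cl)(C1C=CC=C1)C1C=CC=C1 | intermediate
15 | (2E,4S,7E,10E,12S)-4-[(2S)-1-iodopropan-2-yl]-4,8,12,16-tetramethylheptadeca-2,7,10,15-tetraen-1-yl 2,2-dimethylpropanoate | CC(C)=CCC[C@H](C)/C=C/C/C(C)=C/CC[C@](/C=C/COC(=O)C(C)(C)C)(C)[C@H](C)CI | intermediate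
16 | ethyl 2-methylbuta-2,3-dienoate | CCOC(=O)C(C)=C=C | starting material
17 | 2-methylbuta-2,3-dien-1-ol | OCC(C)=C=C | intermediate
18 | primary alkyllithium from 15 (C–Li in place of C–I, all else unchanged) | CC(C)=CCC[C@H](C)/C=C/C/C(C)=C/CC[C@](/C=C/COC(=O)C(C)(C)C)(C)[C@H](C)C[Li] | intermediate
19 | primary alkylmagnesium bromide from 18 (C–MgBr in place of C–Li) | CC(C)=CCC[C@H](C)/C=C/C/C(C)=C/CC[C@](/C=C/COC(=O)C(C)(C)C)(C)[C@H](C)C[Mg]Br | intermediate
20 | bromomagnesium 2-methylbuta-2,3-dien-1-olate | C=C=C(C)CO[Mg]Br | intermediate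
21 | cyclic alkenylmagnesium alkoxide: 4-methyl-2,5-dihydro-1,2-oxamagnesole whose C-3 carries the chain of 19 through the new CH2–CH2 bond | CC(C)=CCC[C@H](C)/C=C/C/C(C)=C/CC[C@](/C=C/COC(=O)C(C)(C)C)(C)[C@H](C)CCC1=C(C)CO[Mg]1 | intermediate
22 | (2Z)-2-[(2S,3R,4R)-2-ethenyl-3,4-dimethyl-3-[(3E,6E,8S)-4,8,12-trimethyltrideca-3,6,11-trien-1-yl]cyclohexylidene]propan-1-ol | CC(C)=CCC[C@H](C)/C=C/C/C(C)=C/CC[C@]1(C)[C@H](C)CC/C(=C(\C)CO)[C@H]1C=C | intermediate
23 | 3-[(1S,2R,3R,6Z)-6-(1-hydroxypropan-2-ylidene)-2,3-dimethyl-2-[(3E,6E,8S)-4,8,12-trimethyltrideca-3,6,11-trien-1-yl]cyclohexyl]propanal | CC(C)=CCC[C@H](C)/C=C/C/C(C)=C/CC[C@]1(C)[C@H](C)CC/C(=C(\C)CO)[C@H]1CCC=O | intermediate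
24 | CNP0327981.1, (2Z)-2-[(2S,3R,4R)-2-(3-hydroxypropyl)-3,4-dimethyl-3-[(3E,6E,8S)-4,8,12-trimethyltrideca-3,6,11-trien-1-yl]cyclohexylidene]propan-1-ol | CC(C)=CCC[C@H](C)/C=C/C/C(C)=C/CC[C@]1(C)[C@H](C)CC/C(=C(\C)CO)[C@H]1CCCO | target

**Count and risks**

Total step count: 13. Longest linear sequence: 10 steps (steps 1, 2, 3, 4, 6, 7, 9, 11, 12, 13).

Steps most likely to fail:

1. Step 11 (Proposed new method). What may go wrong: copper-mediated allylic substitution of the alkylmagnesium on the pivalate of a second molecule may outrun carbomagnesiation of the allene, or the chelated alkenylmagnesium may not ring-close before work-up and is then simply protonated. The fallback makes the two bonds one after the other by known chemistry and sets out from 15. Alkylation of 15 at the propargylic carbon of 1,3-dilithiopropyne (THF, −78 → 0 °C), followed by methylation of the resulting acetylide with MeI in the same flask, should give the enyne (2E,4R,7E,10E,12S)-4-[(2R)-hex-4-yn-2-yl]-4,8,12,16-tetramethylheptadeca-2,7,10,15-tetraen-1-yl 2,2-dimethylpropanoate F1. Palladium-catalysed intramolecular allylpalladation of the alkyne with carbonylative termination (Pd(PPh3)4, CO, MeOH/AcOH, 45 °C) should then add the allyl terminus and the metal syn across the triple bond and deliver methyl (2Z)-2-[(2S,3R,4R)-2-ethenyl-3,4-dimethyl-3-[(3E,6E,8S)-4,8,12-trimethyltrideca-3,6,11-trien-1-yl]cyclohexylidene]propanoate F2, with the ester cis to the ring CH. Reduction with i-Bu2AlH rejoins the route at 22.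

2. Step 9. What may go wrong: zerovalent palladium may also ionise the allylic pivalate or equilibrate the 2-methylallyl fragment, eroding site selectivity and E geometry. The fallback avoids palladium and sets out from 10 and 13. Copper-mediated alkynylation of the allylic bromide (CuI, K2CO3, NaI, DMF, 20 °C) should give the skipped enyne (2E,4S,7E,12S)-4-[(2S)-1-iodopropan-2-yl]-4,8,12,16-tetramethylheptadeca-2,7,15-trien-10-yn-1-yl 2,2-dimethylpropanoate F3. Ruthenium-catalysed trans-hydrosilylation ([Cp*Ru(MeCN)3]PF6, (EtO)3SiH, CH2Cl2) should give the alkenylsilane (2E,4S,7E,10Z,12S)-4-[(2S)-1-iodopropan-2-yl]-4,8,12,16-tetramethyl-10-(triethoxysilyl)heptadeca-2,7,10,15-tetraen-1-yl 2,2-dimethylpropanoate F4 (its C-11 silyl regioisomer converges on the same alkene). Protodesilylation (CuI, Bu4NF, THF) rejoins the route at 15.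

3. Step 12. What may go wrong: the rhodium hydride may engage or isomerise the skipped diene of the side chain, or the hindered vinyl group may react too slowly. The fallback uses boron instead and sets out from 22. Iridium-catalysed hydroboration of the vinyl group with pinacolborane ([Ir(cod)Cl]2, dppm, CH2Cl2; the hydroxyl is borylated in passing and freed on work-up) should give the boronate (2Z)-2-[(2S,3R,4R)-3,4-dimethyl-2-[2-(4,4,5,5-tetramethyl-1,3,2-dioxaborolan-2-yl)ethyl]-3-[(3E,6E,8S)-4,8,12-trimethyltrideca-3,6,11-trien-1-yl]cyclohexylidene]propan-1-ol F5. Matteson homologation (BrCH2Cl, n-BuLi, THF, −78 → 20 °C) should give the one-carbon-longer boronate (2Z)-2-[(2S,3R,4R)-3,4-dimethyl-2-[3-(4,4,5,5-tetramethyl-1,3,2-dioxaborolan-2-yl)propyl]-3-[(3E,6E,8S)-4,8,12-trimethyltrideca-3,6,11-trien-1-yl]cyclohexylidene]propan-1-ol F6. Oxidation (NaOH, H2O2) rejoins the route at 24.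

**Further compounds**

F1 | step 11 | (2E,4R,7E,10E,12S)-4-[(2R)-hex-4-yn-2-yl]-4,8,12,16-tetramethylheptadeca-2,7,10,15-tetraen-1-yl 2,2-dimethylpropanoate | CC(C)=CCC[C@H](C)/C=C/C/C(C)=C/CC[C@](/C=C/COC(=O)C(C)(C)C)(C)[C@H](C)CCC#CC
F2 | step 11 | methyl (2Z)-2-[(2S,3R,4R)-2-ethenyl-3,4-dimethyl-3-[(3E,6E,8S)-4,8,12-trimethyltrideca-3,6,11-trien-1-yl]cyclohexylidene]propanoate | CC(C)=CCC[C@H](C)/C=C/C/C(C)=C/CC[C@]1(C)[C@H](C)CC/C(=C(\C)C(=O)OC)[C@H]1C=C
F3 | step 9 | (2E,4S,7E,12S)-4-[(2S)-1-iodopropan-2-yl]-4,8,12,16-tetramethylheptadeca-2,7,15-trien-10-yn-1-yl 2,2-dimethylpropanoate | CC(C)=CCC[C@H](C)C#CC/C(C)=C/CC[C@](/C=C/COC(=O)C(C)(C)C)(C)[C@H](C)CI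
F4 | step 9 | (2E,4S,7E,10Z,12S)-4-[(2S)-1-iodopropan-2-yl]-4,8,12,16-tetramethyl-10-(triethoxysilyl)heptadeca-2,7,10,15-tetraen-1-yl 2,2-dimethylpropanoate | CC(C)=CCC[C@H](C)/C=C(\[Si](OCC)(OCC)OCC)C/C(C)=C/CC[C@](/C=C/COC(=O)C(C)(C)C)(C)[C@H](C)CI
F5 | step 12 | (2Z)-2-[(2S,3R,4R)-3,4-dimethyl-2-[2-(4,4,5,5-tetramethyl-1,3,2-dioxaborolan-2-yl)ethyl]-3-[(3E,6E,8S)-4,8,12-trimethyltrideca-3,6,11-trien-1-yl]cyclohexylidene]propan-1-ol | CC(C)=CCC[C@H](C)/C=C/C/C(C)=C/CC[C@]1(C)[C@H](C)CC/C(=C(\C)CO)[C@H]1CCB1OC(C)(C)C(C)(C)O1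
F6 | step 12 | (2Z)-2-[(2S,3R,4R)-3,4-dimethyl-2-[3-(4,4,5,5-tetramethyl-1,3,2-dioxaborolan-2-yl)propyl]-3-[(3E,6E,8S)-4,8,12-trimethyltrideca-3,6,11-trien-1-yl]cyclohexylidene]propan-1-ol | CC(C)=CCC[C@H](C)/C=C/C/C(C)=C/CC[C@]1(C)[C@H](C)CC/C(=C(\C)CO)[C@H]1CCCB1OC(C)(C)C(C)(C)O1
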